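Start from 18.0 mM: this is the break-even level of second substrate, the concentration at which, with the coupling partner at its solubility, starting material goes to target and to cross product at equal rates, so that the selectivity factor is one.

    starting material ⇌ dormant form (K1 = 0.44, k1 = 0.28 /h)
    second substrate + coupling partner → second product (k2 = 0.21 /M/h)
    starting material + coupling partner → target (k3 = 1.0 /M/h)
    starting material + second substrate → cross product (k4 = 0.46 /M/h)
    solid reagent ⇌ coupling partner, rate k5*(cs5 - [coupling partner]) while solid is left; crystals form when [coupling partner] > cs5 (cs5 = 8.3 mM, k5 = 0.28 /h)
    coupling partner + protic impurity → quenched reagent (k6 = 15 /M/h)

| setting | north-east | south-west | east | north-west |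
|---|---|---|---|---|
| starting material | 20 mM (fed, over 8.0 d) | 20 mM | 20 mM | 20 mM |
| second substrate | 40.0 mM | 40.0 mM | 40.0 mM (fed, over 8.0 d) | 40.0 mM (in portions, 4, over 8.0 d) |
| protic impurity | 1.00 mM | 1.00 mM | 1.00 mM | 1.00 mM |
| solid reagent | 40.0 mM | 40.0 mM | 40.0 mM | 40.0 mM |
| time | 20 d | 20 d | 20 d | 20 d |
| remark | all else is in the flask from the start; the feed brings no volume worth counting | everything together at the start | all else is in the flask from the start; the feed brings no volume worth counting | first portion at the start, last at 8.0 d |

- solid, in amounts per volume of the solution: solid reagent
- at the start none of the solid reagent is in solution
- run time (north-east): 20 d

- which flask leads in amount of target, in percent of the starting material charged ("all alike" within 1.5 percentage points) (north-east / south-west / east / north-west / all alike)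
- how much target is there at the end, in percent of the starting material charged: north-east
- how much target is there at the end, in percent of the starting material charged: south-west
- how much target is there at the end, in percent of the starting material charged: east
- how much target is there at the end, in percent of the starting material charged: north-west

You have to decide how the second substrate goes in, and the even split is the zero of your scale. At any moment target takes break-even/(break-even + second substrate) of what reacts. Both routes leave from free starting material, so the dormant form slows them alike and the share stands. The coupling partner can be taken as near solubility, since dissolving can supply 2.32 mM/h, more than the 0.360 mM/h that the charges could draw.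

South-west starts at 40.0 mM of second substrate, so target's share opens at 31.1 %, and north-east starts from the same level. In east, my reckoning ignores consumption, and the feed reaches break-even at 3.61 d. Over that stretch second substrate averages half of break-even, target's share is 66.7 %, and 52.7 % of the starting material reacts. The remainder reacts at shares between the even split and 31.1 %. At their mean, 40.5 %, I get 54.3 % for east. In north-west the first portion of 10.0 mM stands below break-even, and I place north-west near east without a figure of my own. Your next run: charge the starting material and solid reagent whole, and feed the second substrate.

The forecast names east, with 57 % (range 53 % to 61 %), north-west 56 %, north-east 40.5 % and south-west 36.5 %: “Selectivity therefore depends on keeping the second substrate low while starting material is present.” My figure for east lies below its figure.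

The flasks give north-east 40.9 %, south-west 35.6 %, east 57.6 % and north-west 55.6 %, so east leads, by 2 percentage points over north-west.

East ends 7.6 points above the even split, and half of its turnover to target up to the asked time was done by 2.87 d, earlier than the 3.61 d at which the feed, consumption ignored, reaches break-even. In the neighbour of east charged with 10 mM of solid reagent, the same ratio taken with the coupling partner present at 20.0 d, 0.158 mM, gives a break-even of 0.344 mM against 24.7 mM of second substrate, and that flask ends with target at 32.9 % and cross product at 65.0 %.

The numbers of this flask were set for the occasion; the run is a simulation.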